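**Plan** (target numbered as a bicyclo[3.2.1]octene: C1 allyl bridgehead, C2=C3(OMe), C4 OAc, C5 OMe bridgehead, C6 aryl, C7 methyl, C8 ketone bridge)
1. Retrosynthetic cuts, in order: C4–O (acetate installed last, with inversion). Then C1–C7 (retro-pinacol, C7 returns to C8), C1–allyl and C8–O. Finally C7–C8 and C5–C6 (retro [2+2]), which leads to 2,6-dimethoxy-1,4-benzoquinone and (E)-methyl isoeugenol.
2. Enabling feature: in the cyclopentanone ring C1–C8–C5–C6–C7, the ketone C8 sits next to quaternary C1, and C1 is the allylic end of the enol ether C2=C3–OMe. A cation at C1 is therefore methoxy-stabilised, so this ring can be grown from the cyclobutanol ring C8–C5–C6–C7.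
3. Forward order: the six-membered ring C1–C2–C3–C4–C5–C8 is the quinone ring, and the four-membered ring is fused on by [2+2]. C4=O is reduced, C8 is hydroxylated and allyl is added to C1=O. Ionisation at C1 then moves C7 from C8 to C1, so the four-membered ring becomes five-membered and fused [4.2.0] becomes bridged [3.2.1].
4. Stereochemistry: C5, C6, C7 and the absolute sense come from the TADDOLate–titanium [2+2]. C1 comes from the suprafacial shift. C4 comes from convex-face hydride delivery followed by Mitsunobu inversion.

Key step: step 5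

Remark 1: the (R,R)-TADDOLate complex of tetravalent titanium is assumed to give 3 in the absolute sense drawn; if the sense is opposite, (S,S)-TADDOL is used.
Remark 2: carbinol 7 is drawn as the convex-face adduct; its new centre is ionised in step 5, so its configuration does not matter.
Remark 3: the Why lines use target locants. Bicyclo[4.2.0] locants 1, 2, 3, 4, 5, 6, 7, 8 correspond to target C8, C1, C2, C3, C4, C5, C6, C7. In the [4.2.0] series, exo means the side of the angular substituents and endo means under the six-membered ring. In the [3.2.1] series, exo means the side of the C8 bridge.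

Step 1
Reactants: 1 2,6-dimethoxy-1,4-benzoquinone; 2 (E)-methyl isoeugenol
Product: 3 cis-fused 7-exo-(3,4-dimethoxyphenyl)-4,6-dimethoxy-8-endo-methylbicyclo[4.2.0]oct-3-ene-2,5-dione
Conditions: TiCl2(OiPr)2 (1.2 equiv), (R,R)-TADDOL (1.3 equiv), 4 Å MS, CH2Cl2/toluene, −78 °C; H2O
Reagents that add atoms: none
Why: Lewis acid-promoted stepwise [2+2] cycloaddition of a 2-alkoxy-1,4-benzoquinone with an (E)-propenylarene: the nucleophilic CHMe carbon of 2 should add to one of the two equivalent ring CH carbons of the chelated quinone, the benzylic cation should collapse on the neighbouring titanium enolate carbon C(OMe) on the same face (cis fusion) with the aryl group exo, away from the metal-bearing ring, and trans to methyl, and the C2-symmetric TADDOLate should shield one quinone face, which sets C5, C6 and C7 absolutely.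

Step 2
Reactants: 3 cyclobutane-fused enedione
Product: 4 7-exo-(3,4-dimethoxyphenyl)-5-hydroxy-4,6-dimethoxy-8-endo-methylbicyclo[4.2.0]oct-3-en-2-one (5-OH trans to 6-OMe)
Conditions: NaBH4, CeCl3·7H2O, MeOH, −78 °C
Reagents that add atoms: none
Why: Luche reduction: the vinylogous ester carbonyl (future C1) is inert, so only ketone C4 should be reduced in 1,2-fashion, and hydride should enter from the convex face, anti to the pseudoaxial C5–C6 bond (cerium chelation by C=O and the angular OMe predicts the same face), which places OH trans to the C5 methoxy group, the epimer that step 6 inverts.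

Step 3
Reactants: 4 hydroxy vinylogous ester
Product: 6 7-exo-(3,4-dimethoxyphenyl)-4,6-dimethoxy-8-endo-methyl-1,5-bis(trimethylsilyloxy)bicyclo[4.2.0]oct-3-en-2-one, via angular hydroxy ketone 5 (not isolated)
Conditions: KN(SiMe3)2 (2.3 equiv), THF, −78 °C; 2-(phenylsulfonyl)-3-phenyloxaziridine, −78 °C; Me3SiCl (3 equiv), −78 → 0 °C
Reagents that add atoms: 2-(phenylsulfonyl)-3-phenyloxaziridine O=S(=O)(c1ccccc1)N1OC1c1ccccc1; chlorotrimethylsilane C[Si](C)(C)Cl
Why: Kinetic alpha-prime deprotonation of the vinylogous ester (the hydrogen on C8 is the only alpha hydrogen) followed by enolate hydroxylation with an N-sulfonyloxaziridine, which can reach only the convex face so the ring fusion stays cis, while silylation in the same flask blocks a premature alpha-ketol shift and masks both alkoxides.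

Step 4
Reactants: 6 bis(silyl ether) ketone
Product: 7 2-allyl-7-exo-(3,4-dimethoxyphenyl)-4,6-dimethoxy-8-endo-methyl-1,5-bis(trimethylsilyloxy)bicyclo[4.2.0]oct-3-en-2-ol
Conditions: CH2=CHCH2MgBr (1.5 equiv), THF, −78 °C; pH 7 buffer; filtration through Et3N-deactivated silica
Reagents that add atoms: allylmagnesium bromide C=CC[Mg]Br
Why: 1,2-Addition of a Grignard reagent to a vinylogous ester (the first half of a Stork–Danheiser sequence): the small allyl reagent should tolerate the neopentyl carbonyl, and the new carbinol centre is erased again in step 5.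

Step 5
Reactants: 7 allyl carbinol
Product: 10 1-allyl-6-exo-(3,4-dimethoxyphenyl)-4-endo-hydroxy-3,5-dimethoxy-7-endo-methylbicyclo[3.2.1]oct-2-en-8-one, via dienyl oxocarbenium ion 8 (not isolated), via trimethylsilyl ether 9 (not isolated)
Conditions: PPTS (10 mol %), CH2Cl2, −20 → 0 °C; then MeOH, 0 °C
Reagents that add atoms: none
Why: Mild acid should ionise the tertiary bis-allylic C1–OH to cation 8, delocalised over C1–C2–C3 and capped by the C3 methoxy group; the C8–C7 bond then shifts to C1 and the C8 siloxy group collapses to the ketone, releasing the strain of the four-membered ring, after which methanol removes the C4 silyl group. The closest known reaction type is the pinacol/semipinacol ring expansion of 1-(1-hydroxyalkyl)cyclobutanol silyl ethers, with ionisation as in the acid step of a Stork–Danheiser transposition. No ring is closed end to end: a suprafacial 1,2-shift inserts C1 into the ring C8–C5–C6–C7, giving the ring C1–C8–C5–C6–C7 and turning fused bicyclo[4.2.0] into bridged bicyclo[3.2.1]. The new stereocentre C1 is fixed by the tether, since C7 can reach only the concave face of the planar cation and the allyl group is pushed to the convex side, while C7 migrates with retention and C4, C5 and C6 are untouched. The step needs migration of C7 rather than C5, which is secured because the C8–C5 bond lies in the nodal plane of the cation (it is part of the six-membered ring) whereas C8–C7 can align with the empty orbital. It also needs the shift to outrun hydrolysis to the transposed enone, which is secured because the one equivalent of water released is taken up by the departing silyl group.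

Step 6
Reactants: 10 endo alcohol
Product: 11 target, 4-exo-acetoxy-1-allyl-6-exo-(3,4-dimethoxyphenyl)-3,5-dimethoxy-7-endo-methylbicyclo[3.2.1]oct-2-en-8-one
Conditions: AcOH, PPh3, DIAD, toluene, 0 °C → rt
Reagents that add atoms: acetic acid CC(=O)O
Why: Mitsunobu reaction: SN2 displacement of the activated endo alcohol by acetate from the open exo face (the side of the C8 bridge) should invert C4 and install the ester in one operation, under near-neutral conditions that spare the beta-hydroxy ketone from retro-aldol cleavage.

**Compound list**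
1 | 2,6-dimethoxy-1,4-benzoquinone | COC1=CC(=O)C=C(OC)C1=O | starting material
2 | (E)-methyl isoeugenol, (E)-1,2-dimethoxy-4-(prop-1-enyl)benzene | C/C=C/c1ccc(OC)c(OC)c1 | starting material
3 | cis-fused cyclobutane enedione (angular H and OMe cis; aryl cis to angular OMe; methyl trans to aryl) | O=C1C=C(OC)C(=O)[C@@]2(OC)[C@H](c3ccc(OC)c(OC)c3)[C@@H](C)[C@@H]12 | intermediate
4 | 5-hydroxy vinylogous ester (OH trans to angular OMe) | O=C1C=C(OC)[C@@H](O)[C@@]2(OC)[C@H](c3ccc(OC)c(OC)c3)[C@@H](C)[C@@H]12 | intermediate
5 | 1,5-dihydroxy ketone (angular OH cis to angular OMe; present as the dipotassium alkoxide) | O=C1C=C(OC)[C@@H](O)[C@@]2(OC)[C@H](c3ccc(OC)c(OC)c3)[C@@H](C)[C@@]12O | intermediate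
6 | 1,5-bis(trimethylsilyloxy) ketone | O=C1C=C(OC)[C@@H](O[Si](C)(C)C)[C@@]2(OC)[C@H](c3ccc(OC)c(OC)c3)[C@@H](C)[C@@]12O[Si](C)(C)C | intermediate
7 | tertiary allyl carbinol | C=CC[C@]1(O)C=C(OC)[C@@H](O[Si](C)(C)C)[C@@]2(OC)[C@H](c3ccc(OC)c(OC)c3)[C@@H](C)[C@@]12O[Si](C)(C)C | intermediate
8 | dienyl oxocarbenium ion (charge shared by C1 and C3–OMe) | C=CCC1=CC(=[O+]C)[C@@H](O[Si](C)(C)C)[C@@]2(OC)[C@H](c3ccc(OC)c(OC)c3)[C@@H](C)[C@@]12O[Si](C)(C)C | intermediate
9 | 4-endo-trimethylsilyloxy bicyclo[3.2.1]octenone | C=CC[C@]12C=C(OC)[C@@H](O[Si](C)(C)C)[C@](OC)(C1=O)[C@H](c1ccc(OC)c(OC)c1)[C@H]2C | intermediate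
10 | 4-endo-hydroxy bicyclo[3.2.1]octenone | C=CC[C@]12C=C(OC)[C@@H](O)[C@](OC)(C1=O)[C@H](c1ccc(OC)c(OC)c1)[C@H]2C | intermediate
11 | CNP0221003.1, 4-exo-acetate | C=CC[C@]12C=C(OC)[C@H](OC(C)=O)[C@](OC)(C1=O)[C@H](c1ccc(OC)c(OC)c1)[C@H]2C | target

Total step count: 6. Longest linear sequence: 6.

**Steps most likely to fail**

Step 1. The zwitterion may collapse through the carbonyl oxygen or the remote enol ether carbon instead of the methoxy-bearing enolate carbon. The aryl group may take the endo side, and the bulky chiral complex may react slowly or with poor facial discrimination. The fallback separates ring formation from the source of chirality. It sets out from 1 and 2. The cycloaddition is run with an alkoxide-rich TiCl4/Ti(OiPr)4 mixture without ligand at −78 °C to give the racemic cyclobutane F1. Luche reduction gives the racemic alcohol F2. DCC/DMAP esterification with (S)-2-methoxy-2-phenylacetic acid gives two esters that are separated by chromatography, the matched ester F3 and the diastereomeric ester F4. K2CO3/MeOH releases 4 from F3, where the route resumes.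

Step 5. The cation may lose a proton (from the allyl CH2, or from C4 with loss of configuration there), or it may be hydrolysed to the transposed enone faster than the shift occurs. The fallback avoids the cation and installs the allyl group after the ring has grown. It sets out from 5, isolated by an aqueous NH4Cl quench in step 3. Et3SiCl/imidazole silylates only the secondary alcohol to give the triethylsilyl ether F5. KOtBu (0.2 equiv) in THF at 0 °C triggers the alpha-ketol ring expansion of the 1-acylcyclobutanol to the bridgehead carbinol F6. NaH, CS2 and MeI give the bridgehead xanthate F7, which cannot undergo syn elimination. Keck radical allylation (Bu3SnCH2CH=CH2, AIBN, benzene, 80 °C) gives the allyl ketone F8. PPTS/MeOH removes the silyl group and the route is rejoined at 10.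

Step 6. The displacement may be slowed by the flanking quaternary C5, so that SN2′ attack or return of unreacted alcohol dominates. The fallback switches from SN2 to an ionisation pathway. It sets out from 10. MsCl/Et3N gives the mesylate F9. Buffered acetolysis (KOAc, AcOH, 40 °C) proceeds through the bicyclo[3.2.1]oct-3-en-2-yl cation, which should be captured kinetically from the exo (axial) face. Any C2 regioisomer is removed by chromatography. The route is rejoined at 11.

**Further compounds**
F1 | step 1 | racemic cyclobutane enedione (one enantiomer drawn) | O=C1C=C(OC)C(=O)[C@@]2(OC)[C@H](c3ccc(OC)c(OC)c3)[C@@H](C)[C@@H]12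
F2 | step 1 | racemic 5-hydroxy vinylogous ester (one enantiomer drawn) | O=C1C=C(OC)[C@@H](O)[C@@]2(OC)[C@H](c3ccc(OC)c(OC)c3)[C@@H](C)[C@@H]12
F3 | step 1 | (S)-2-methoxy-2-phenylacetate of 4 | O=C1C=C(OC)[C@@H](OC(=O)[C@@H](OC)c3ccccc3)[C@@]2(OC)[C@H](c3ccc(OC)c(OC)c3)[C@@H](C)[C@@H]12
F4 | step 1 | (S)-2-methoxy-2-phenylacetate of the enantiomer of 4 | O=C1C=C(OC)[C@H](OC(=O)[C@@H](OC)c3ccccc3)[C@]2(OC)[C@@H](c3ccc(OC)c(OC)c3)[C@H](C)[C@H]12
F5 | step 5 | 1-hydroxy-5-triethylsilyloxy ketone | O=C1C=C(OC)[C@@H](O[Si](CC)(CC)CC)[C@@]2(OC)[C@H](c3ccc(OC)c(OC)c3)[C@@H](C)[C@@]12O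
F6 | step 5 | 1-hydroxy-4-endo-triethylsilyloxy bicyclo[3.2.1]octenone | O[C@]12C=C(OC)[C@@H](O[Si](CC)(CC)CC)[C@](OC)(C1=O)[C@H](c1ccc(OC)c(OC)c1)[C@H]2C
F7 | step 5 | bridgehead S-methyl xanthate | CSC(=S)O[C@]12C=C(OC)[C@@H](O[Si](CC)(CC)CC)[C@](OC)(C1=O)[C@H](c1ccc(OC)c(OC)c1)[C@H]2C
F8 | step 5 | 1-allyl-4-endo-triethylsilyloxy bicyclo[3.2.1]octenone | C=CC[C@]12C=C(OC)[C@@H](O[Si](CC)(CC)CC)[C@](OC)(C1=O)[C@H](c1ccc(OC)c(OC)c1)[C@H]2C
F9 | step 6 | 4-endo-mesylate of 10 | C=CC[C@]12C=C(OC)[C@@H](OS(C)(=O)=O)[C@](OC)(C1=O)[C@H](c1ccc(OC)c(OC)c1)[C@H]2C
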